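The turnover number, product over free enzyme charged, stays nearly the same from east to north, two runs at one temperature whose substrate differs as well as their loading. At 32 °C and 120 min, east reaches 3180 and north 3220, with twice the loading.

| flask | substrate | free enzyme | temperature | remark | time |
|---|---|---|---|---|---|
| east | 0.016 M | 0.005 mol% | 32 °C | run made earlier |  |
| south | 0.016 M | 0.0075 mol% | 44 °C | run made earlier |  |
| north | 0.024 M | 0.01 mol% | 32 °C | run made earlier |  |
| ochre | 0.016 M | 0.01 mol% | 52 °C |  | 80 min |
| violet | 0.016 M | 0.01 mol% | 37 °C |  | 80 min |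

| run | time / min | product / % |
|---|---|---|
| east | 30.0 | 4.2 |
| east | 60.0 | 8.1 |
| east | 120 | 15.9 |
| east | 150 | 18.5 |
| south | 4.00 | 3.2 |
| south | 8.00 | 5.8 |
| south | 20.0 | 14.9 |
| south | 50.0 | 30.6 |
| north | 30.0 | 9.5 |
| north | 60.0 | 17.9 |
| north | 120 | 32.2 |
| north | 150 | 38.6 |

(scatter of a reading: 0.5 percentage points)

- the numbers in the tables scatter with a standard deviation of 0.5 percentage points

- which flask leads in amount of product, in percent of the substrate charged ("all alike" within 1.5 percentage points) (ochre / violet / all alike)
- how much product is there at the end, in percent of the substrate charged: ochre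
- how much product is there at the end, in percent of the substrate charged: violet

So I read south for how this number grows. Its mean turnover rate falls from 99.3 min⁻¹ up to 20.0 min to 69.8 min⁻¹ afterwards. But a straight line of rate against turnover number reaches zero at 7850: this is the ceiling, the total turnover number, read with the scatter of south.

South gives this ceiling at 44 °C and at no other temperature, so taking it for both flasks is my assumption. The same line gives starting rates of 114 min⁻¹ at 44 °C and 33.7 min⁻¹ at 32 °C. Interpolating their logarithms over temperature gives 55.9 min⁻¹ for violet and 256 min⁻¹ for ochre. The turnover number then rises exponentially towards the ceiling, so I reckon violet at 34.1 % and ochre at 72.7 %.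

The forecast differs: 60 % for ochre, 32 % for violet, and ochre ahead, with the words “This is uncertain, but ochre probably still leads”.

Ochre gives 65.0 % and violet 34.1 %, so ochre leads.

    free enzyme → unfolded enzyme (k = 0.00310 h⁻¹, Ea = 229 kJ mol⁻¹)
    substrate + free enzyme ⇌ complex (K = 1500 M⁻¹, k = 10000 M⁻¹ s⁻¹, Ea = 29.0 kJ mol⁻¹, ΔH = 5.00 kJ mol⁻¹)
    complex → free enzyme + product (k = 3700 h⁻¹, Ea = 85.0 kJ mol⁻¹)
    substrate ⇌ dormant form (K = 1.70, k = 8.30 h⁻¹, Ea = 91.0 kJ mol⁻¹, ΔH = −35.0 kJ mol⁻¹)
    complex → spent catalyst (k = 0.400 h⁻¹, Ea = 100 kJ mol⁻¹)
    (constants at 37 °C)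

Ochre's turnover number is 6500, with 91.9 % of its catalyst as spent catalyst, so ochre makes 7070 product per spent catalyst, fewer than the 7850 read from south. Its turnover number is a share 0.828 of south's ceiling. Holding that share, a neighbour of ochre charged with 0.006 mol% reckons at 39.0 % and gives 39.5 %. In the same way a second neighbour, charged with 0.004 mol%, reckons at 26.0 % and gives 26.4 %, with 39 % of its substrate still unbound.

The runs are simulated with made-up constants.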